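How much target stands beside the other capture product in this flask at 0.20 s, at 10 s and at 10 min? The starting material gives an intermediate, which the first nucleophile turns into target and the second nucleophile into other capture product, or which goes on to solvolysis product; target can also exchange with its isomer, and the second nucleophile can decompose.

| setting | Tuesday's | Thursday's | flask |
|---|---|---|---|
| starting material | 0.50 M | 0.50 M | 0.50 M |
| first nucleophile | 0.90 equiv | 0.90 equiv | 0.900 equiv |
| second nucleophile | 0.75 equiv | 3 equiv | 1.50 equiv |
| remark | run made earlier | run made earlier |  |
| time |  |  | 10 min |

- Tuesday's (time / min: target / %, other capture product / %): 0.667: 1.8, 4.9; 1.33: 2.2, 4.5; 2.50: 2.2, 5.3; 4.00: 2.5, 4.9; 8.00: 1.6, 4.8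
- Thursday's (time / min: target / %, other capture product / %): 0.667: 1.4, 17.9; 1.33: 1.6, 17.3; 2.50: 2.4, 17.2; 4.00: 2.2, 17.4; 8.00: 2.1, 17.5

(standard deviation of a reading: 0.3 percentage points)

1. ratio of target to other capture product at 0.20 s
2. ratio of target to other capture product at 10 s
3. ratio of target to other capture product at 10 min

- steps under discussion: starting material -> intermediate; first nucleophile + intermediate -> target; second nucleophile + intermediate -> other capture product; intermediate -> solvolysis product; target <-> isomer of the product; second nucleophile -> decomposition product

Taken in slow motion, the first instants lie before the first reading at 0.667 min, so neither run shows the intermediate being made and captured. At that first reading both products already stand level within the scatter, and they stay level through the middle of each run and up to 8.00 min. On such a plateau each curve can be replaced by its mean, and the ratio of target to other capture product, divided by the charge ratio of first to second nucleophile, gives a selectivity factor. Tuesday's run gives 0.352 and Thursday's 0.370, although their second-nucleophile charges differ by a factor of 4.00, so the plateau selectivity factor is taken as their mean, 0.361.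

Using charges in place of falling levels needs a check. Thursday's other capture product averages 17.5 % of the starting material, so the mean level of the second nucleophile during capture lies a fraction 0.0291 below its charge, beside a relative gap of 0.0529 between the two factors.

The reckoning here multiplies 0.361 by the flask's charge ratio of 0.600, which gives 0.217 at 10 min. The times 0.20 s and 10 s lie before any reading, and the factor contains whatever exchange with the isomer had finished by the first reading, so for those two times the reckoning commits to 0.217 as an estimate, and the readings cannot show how far the ratio stood from it.

The forecast gives 0.22 at 0.20 s (range 0.19 to 0.36), 0.22 at 10 s and 0.216 at 10 min, noting that “Isomerisation or decomposition faster than 40 s cannot be excluded”. The flask gives 0.515 at 0.20 s, 0.232 at 10 s and 0.220 at 10 min.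

    starting material → intermediate (k = 0.860 s⁻¹)
    first nucleophile + intermediate → target (k = 3.50 M⁻¹ s⁻¹)
    second nucleophile + intermediate → other capture product (k = 4.00 M⁻¹ s⁻¹)
    intermediate → solvolysis product (k = 26.0 s⁻¹)
    target ⇌ isomer of the product (K = 1.40, k = 0.220 s⁻¹)
    second nucleophile → decomposition product (k = 4.50 × 10⁻⁵ s⁻¹)

Divided by the charge ratio, the flask's earliest asked value gives 0.859 against the plateau factor 0.361, and that moment comes earlier than the relaxation half-life of 1.84 s for target and isomer. The ratio falls because target drains into its isomer: with that exchange taken away, the flask ends at 0.527 instead of 0.220. For the neighbour flask charged with 0.540 equiv of first nucleophile, 0.361 gives 0.130, and that flask ends at 0.132.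

The earlier runs and the new flask were generated by integration on assumed constants; the scatter is artificial.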